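## Retrosynthetic overview
1. Target 8 ⇒ 7-fluorosulfate 5. The 7-sulfate is carried as a latent S–F group and unmasked last.
2. 5 ⇒ cyclic sulfate 3 + methoxide. This is the key C–O disconnection: the 4'-O–CH3 bond is made in the same operation that leaves the sulfate on O-3'.
3. 3 ⇒ luteolin 1 + 2 SO2F2.
4. Rings A, C and B are bought intact with luteolin. The only ring made is a temporary five-membered cyclic sulfate (ring D) fused to ring B, closed in step 1 and opened in step 2.

Assumption: the target has no stereocentre, so no enantiomer question arises. It is taken as the free bis(hydrogen sulfate) as drawn, released cold from its salt in the last operation because aryl hydrogen sulfates are acid-labile.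

## Route

Step 1
Reactants: 1 luteolin
Product: 3 luteolin 3',4'-cyclic sulfate 7-fluorosulfate, via luteolin 7,4'-bis(fluorosulfate) 2 (not isolated)
Conditions: SO2F2 (2.2 equiv, metered into the closed flask), MeCN/DMF 4:1, 0 °C; Et3N (3.3 equiv) added last, dropwise, 0 °C to rt, 2 h; cold 0.5 M HCl wash, short SiO2 plug
Reagents that add atoms: sulfuryl fluoride, O=S(=O)(F)F
Why: Sulfur–fluoride exchange (SuFEx) fluorosulfates the acidic 7-OH and 4'-OH, the neighbouring 3'-OH then closes on the 4'-fluorosulfate with loss of fluoride (the usual fate of catechols with SO2F2), and the 5-OH stays free at this stoichiometry because it is locked in the hydrogen bond to C4=O, as in selective 7-O-triflation of 5,7-dihydroxyflavones.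

Step 2
Reactants: 3 luteolin 3',4'-cyclic sulfate 7-fluorosulfate
Product: 5 sodium diosmetin 7-fluorosulfate 3'-sulfate, via sodium 4'-phenoxide 3'-(methyl sulfate) 4 (not isolated)
Conditions: NaOMe (1.00 equiv, titrated 25 wt % solution in MeOH), dry DMF (0.4 M), −40 °C, 15 min; then 30 °C, 4 h; precipitate with MTBE, recrystallise from MeOH/i-PrOH
Reagents that add atoms: sodium methoxide, C[O-].[Na+]
Why: Proposed new method: methoxide serves as a masked CH3(+)/O(2−) pair, attacking the hexavalent sulfur of the strained five-membered aryl cyclic sulfate (orders of magnitude faster than the acyclic S–F group), whereupon the 4'-oxide departs because it is conjugated through ring B with the chromone carbonyl and is about two pKa units less basic than the 3'-oxide (a reversible 1,2-sulfuryl shift between the two oxygens corrects any mis-opening), and the aryl methyl sulfate of 4, an electrophile of dimethyl sulfate strength, passes its methyl group to the 4'-phenoxide of a second molecule by intermolecular SN2 (the intramolecular path cannot reach a linear O–C–O geometry), which forms the 4'-O–CH3 bond, leaves the 3'-sulfate monoanion and uses every atom of NaOMe, the closest known reaction types being alkaline solvolysis of catechol cyclic sulfate and Williamson O-methylation of phenoxides with dimethyl sulfate.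

Step 3
Reactants: 5 sodium diosmetin 7-fluorosulfate 3'-sulfate
Product: 8 luteolin 4'-methyl ether 7,3'-disulfate (target), via 7-(methyl sulfate) diester 6 (not isolated), via sodium ammonium disulfate salt 7 (not isolated)
Conditions: NaOMe (1.1 equiv), NH3 (7 M in MeOH, ca. 50 equiv), 0 °C to rt, 2 h; evaporate; aq HCl (2.0 equiv), 0 °C; C18 desalting (cold H2O, then H2O/MeOH); lyophilise
Reagents that add atoms: sodium methoxide, C[O-].[Na+] (its oxygen stays on sulfur); ammonia, N (nitrogen only in the ammonium counter-ion of 7)
Why: This is the known two-stage unmasking of an aryl fluorosulfate, in which methoxide displaces fluoride at sulfur (SuFEx alcoholysis) and the large excess of NH3 strips the methyl group of diester 6 by SN2 faster than the chelated 5-oxide can be alkylated, while aryl sulfate monoesters are inert to base and are only protonated by cold dilute HCl.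

## Compound list
1 | luteolin (5,7,3',4'-tetrahydroxyflavone) | O=c1cc(-c2ccc(O)c(O)c2)oc2cc(O)cc(O)c12 | starting material
2 | luteolin 7,4'-bis(fluorosulfate), 3'-OH and 5-OH free | O=c1cc(-c2ccc(OS(=O)(=O)F)c(O)c2)oc2cc(OS(=O)(=O)F)cc(O)c12 | intermediate
3 | 2-(2,2-dioxo-1,3,2-benzodioxathiol-5-yl)-5-hydroxy-4-oxo-4H-chromen-7-yl fluorosulfate (luteolin 3',4'-cyclic sulfate 7-fluorosulfate) | O=c1cc(-c2ccc3c(c2)OS(=O)(=O)O3)oc2cc(OS(=O)(=O)F)cc(O)c12 | intermediate
4 | sodium 4'-phenoxide of luteolin 7-fluorosulfate 3'-(methyl sulfate) | COS(=O)(=O)Oc1cc(-c2cc(=O)c3c(O)cc(OS(=O)(=O)F)cc3o2)ccc1[O-].[Na+] | intermediate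
5 | sodium 5-[7-(fluorosulfonyloxy)-5-hydroxy-4-oxo-4H-chromen-2-yl]-2-methoxyphenyl sulfate (diosmetin 7-fluorosulfate 3'-sulfate, sodium salt) | COc1ccc(-c2cc(=O)c3c(O)cc(OS(=O)(=O)F)cc3o2)cc1OS(=O)(=O)[O-].[Na+] | intermediate
6 | diosmetin 7-(methyl sulfate) 3'-sulfate, sodium salt | COc1ccc(-c2cc(=O)c3c(O)cc(OS(=O)(=O)OC)cc3o2)cc1OS(=O)(=O)[O-].[Na+] | intermediate
7 | diosmetin 7,3'-disulfate, sodium ammonium salt | COc1ccc(-c2cc(=O)c3c(O)cc(OS(=O)(=O)[O-])cc3o2)cc1OS(=O)(=O)[O-].[Na+].[NH4+] | intermediate
8 | luteolin 4'-methyl ether 7,3'-disulfate (diosmetin 7,3'-bis(hydrogen sulfate)), achiral | COc1ccc(-c2cc(=O)c3c(O)cc(OS(=O)(=O)O)cc3o2)cc1OS(=O)(=O)O | target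

## Count and risks
Total step count: 3. Longest linear sequence: 3.

**Step 2 (the proposed new step).**
- Risks: some opening towards the 3'-oxide, attack of the 4'-phenoxide on the S–F group of another molecule, and loss of the methyl group to MeOH.
- Fallback, known chemistry only, from 3 back to 5: open the cyclic sulfate with hydroxide instead of methoxide (NaOH 1.0 equiv, kept at pH 10 or below, MeCN/H2O, 0 °C). This is the classical alkaline hydrolysis of catechol cyclic sulfates, which frees the phenol para to the acceptor as in nitrocatechol sulfate. It gives sodium luteolin 7-fluorosulfate 3'-sulfate F1. The 4'-OH of F1 is its only unchelated phenol, and it is methylated by an ordinary Williamson reaction with an external electrophile (MeI 1.1 equiv, Na2CO3, DMF, rt) to give 5.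

**Step 1.**
- Risks: fluorosulfation of the 5-OH, and diaryl sulfate oligomers formed from free phenoxides and the reactive cyclic sulfate.
- Fallback from 1 back to 3, with the two sites addressed one at a time through temporary catechol protection: heat 1 with Ph2CCl2 in diphenyl ether at 175 °C to give luteolin 3',4'-diphenylmethylene ketal F2. Treat this with SO2F2 (1.1 equiv) and Et3N to give the ketal 7-fluorosulfate F3. Cleave the ketal in AcOH/H2O 4:1 at reflux, which the acid-stable S–F group survives, to give luteolin 7-fluorosulfate F4. Close the catechol with SO2F2 (1.05 equiv) and Et3N, passing through 2, to give 3.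

**Step 3.**
- Risks: S–OAr scission at the activated 7-position, and 5-O-methylation by diester 6.
- Fallback from 5 back to 7, with no alkylating diester involved: treat 5 with benzohydroxamic acid (1.5 equiv) in aqueous NH3/NH4HCO3 buffer (pH about 8.5) with MeCN at 37 °C. The hydroxamate oxygen displaces fluoride to give the O-(aryloxysulfonyl) benzohydroxamate F5. This collapses by Lossen rearrangement directly to the aryl sulfate, giving salt 7, which is acidified as in the route.

## Further compounds
F1 | step 2 | sodium luteolin 7-fluorosulfate 3'-sulfate (4'-OH and 5-OH free) | O=c1cc(-c2ccc(O)c(OS(=O)(=O)[O-])c2)oc2cc(OS(=O)(=O)F)cc(O)c12.[Na+]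
F2 | step 1 | luteolin 3',4'-diphenylmethylene ketal | O=c1cc(-c2ccc3c(c2)OC(c2ccccc2)(c2ccccc2)O3)oc2cc(O)cc(O)c12
F3 | step 1 | luteolin 3',4'-diphenylmethylene ketal 7-fluorosulfate | O=c1cc(-c2ccc3c(c2)OC(c2ccccc2)(c2ccccc2)O3)oc2cc(OS(=O)(=O)F)cc(O)c12
F4 | step 1 | luteolin 7-fluorosulfate | O=c1cc(-c2ccc(O)c(O)c2)oc2cc(OS(=O)(=O)F)cc(O)c12
F5 | step 3 | diosmetin 3'-sulfate (sodium salt) 7-O-sulfonyl benzohydroxamate | COc1ccc(-c2cc(=O)c3c(O)cc(OS(=O)(=O)ONC(=O)c4ccccc4)cc3o2)cc1OS(=O)(=O)[O-].[Na+]
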